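## Analysis of the target

Target 18 joins a 5-chloro-6,8-dihydroxyisocoumarin to a trisubstituted oxolane (ring C) through an (E,E)-buta-1,3-diene running from C3 of the isocoumarin to C2' of the oxolane. In the isocoumarin, ring A is the benzenoid ring C4a–C8a and ring B is the pyranone O2/C1/C3/C4.

All three stereocentres lie in ring C: C2' (R, dienyl), C3' (S, hydroxyl) and C5' (R, methyl). The dienyl group is trans to both the hydroxyl and the methyl group, which are cis to each other. This is the array of a 2-deoxy-D-erythro-pentofuranose with a methyl group on the α face of the anomeric carbon and with C5 turned into the first diene carbon.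

The sensitive functions are:
- the enol lactone of ring B, which alkoxide, hydroxide and amines open;
- the C2'–O1' bond, which is allylic to an extended π system and can ionise under acid with loss of configuration;
- the diene, which excludes hydrogenolysis and strong electrophiles;
- the aryl chloride.

Ring A is pentasubstituted. C4a, where ring B must be attached, is meta to both oxygens and flanked by C5–Cl and the carboxyl carbon, so electrophilic substitution and ortho-lithiation go to C7 instead. Chlorine must also sit on C5 and not on C7. The final deprotection must spare lactone, diene and allylic ether, which rules out methyl and benzyl ethers on the phenols.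

## Retrosynthetic reasoning

**18 ⇐ 17.** The last operation is the removal of three silyl groups. Silyl ethers are the only phenol protection that comes off under buffered fluoride, which neither opens ring B nor ionises the C2'–O1' bond.

**17 ⇐ 15 + 12 (key disconnection).** Ring B is cut at C4–C4a and at O2–C3. This is the bond at the arene carbon that classical chemistry cannot reach, but in acid 15 this C–H is the only one ortho to the carboxyl group and is acidified by the neighbouring chlorine. A carboxylate-directed C–H metalation therefore addresses exactly C4a without any handle on the arene. The C3/C4 unit with its dienyl substituent is an acylmethyl carbene, available from sulfoxonium ylide 12. The forward step must form C4a–C4, then close O2–C3 by lactonisation. It joins the two halves and builds ring B in one operation, and the arene partner shrinks to a protected, purchasable benzoic acid. Until that moment the diene is conjugated to a ketone, which protects the C2'–O1' bond against ionisation.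

**12 ⇐ 10 ⇐ 9 ⇐ 7 + 8.** The ylide carbon (the future C4) is attached by C-acylation of a sulfur ylide with the acid chloride 11 of acid 10. The diene is cut at the double bond next to ring C: a vinylogous phosphonate 8 brings four carbons and the E geometry of the second alkene to aldehyde 7. This keeps the side chain linear and uses the former C5 of the sugar as the first diene carbon.

**7 ⇐ 6 ⇐ 5.** The aldehyde comes from the primary alcohol 6, which is uncovered from bis-silyl ether 5 by the rate difference between primary and secondary silyl ethers.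

**5 ⇐ 4 ⇐ 2 ⇐ 1.** The C5'–CH3 bond is cut. A methyl donor adds to the oxocarbenium ion derived from anomeric acetate 4, and the C3 silyloxy group steers it to the cis face, so only the one stereocentre that the chiral pool does not supply has to be made. Lactone 1 supplies C2' and C3' with fixed configuration and all ring carbons.

**15 ⇐ 13.** The chlorine is bought in place in acid 13, so the C5/C7 regiochemistry problem never arises. Only silylation is needed.

## Alternatives that were turned down

Alternative 1: The textbook disconnection cuts the central single bond of the diene between two finished halves. The forward step would be a Stille coupling (zerovalent palladium) of iodovinyl isocoumarin A1 with vinylstannane A2. It was turned down for three reasons: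
- A1 needs its own isocoumarin synthesis with chlorine on C5 and a two-carbon handle on C3. This goes through a chlorinated toluate or homophthalate, where chlorination must discriminate C5 from C7 and several steps are spent before any coupling.
- The coupling itself forms one bond and no ring.
- Both halves must carry a metal or halide handle, so the total step count rises without shortening the longest sequence.

Alternative 2: Ring B is cut at the same two bonds as in the chosen route, but through an o-alkynylbenzoate. Sonogashira coupling of aryl iodide A3 with dienyne A4 would give A5, followed by 6-endo-dig cycloisomerisation. It was turned down for three reasons: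
- A3 needs iodine on exactly the carbon that iodination and directed lithiation avoid, so it would demand a diazonium route or a de novo arene.
- A4 is a terminal dienyne prone to polymerisation.
- The 6-endo versus 5-exo (phthalide) outcome is not secure for an alkyne with a conjugated dienyl substituent.

Alternative 3: Ring C is closed last at O1'–C2' by 5-endo opening of the trans dienyl epoxide A6 by the C5' hydroxyl, with inversion at C2'. It was turned down for three reasons:
- A6 carries the same three stereocentres as the target in a less accessible arrangement, so nothing is simplified.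
- The epoxide would have to be placed selectively on the distal alkene of a triene conjugated to the isocoumarin.
- Activation of a trienyl epoxide runs through a delocalised cation, with scrambling at C2' and attack at the vinylogous positions. Lactone 1 gives C2' and C3' for free.

Key step: step 10

Assumption: 2-deoxy-D-ribono-1,4-lactone (1) is taken as purchasable; it is otherwise one step from 2-deoxy-D-ribose by bromine-water oxidation.

## Route

Step 1
Reactants: 1 2-deoxy-D-ribono-1,4-lactone
Product: 2 (4S,5R)-4-(tert-butyldimethylsilyloxy)-5-[(tert-butyldimethylsilyloxy)methyl]oxolan-2-one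
Conditions: TBSCl (2.5 equiv), imidazole, DMF, 23 °C
Reagents that add atoms: tert-butyldimethylsilyl chloride CC(C)(C)[Si](C)(C)Cl
Why: Standard silylation of both hydroxyl groups; no stereocentre is touched, and ether-type (non-participating) protection at C3 is needed for the facial control in step 3.

Step 2
Reactants: 2 (4S,5R)-4-(tert-butyldimethylsilyloxy)-5-[(tert-butyldimethylsilyloxy)methyl]oxolan-2-one
Product: 4 (4S,5R)-4-(tert-butyldimethylsilyloxy)-5-[(tert-butyldimethylsilyloxy)methyl]oxolan-2-yl acetate (mixture of anomers), via aluminium lactolate 3 (not isolated)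
Conditions: i-Bu2AlH, CH2Cl2, −78 °C; then pyridine, DMAP, Ac2O, −78 → −20 °C
Reagents that add atoms: acetic anhydride CC(=O)OC(C)=O; diisobutylaluminium hydride CC(C)C[AlH]CC(C)C (aluminium only in 3)
Why: One-pot reductive acetylation of a lactone; the tetrahedral aluminium lactolate 3 is stable at −78 °C and is acetylated in place, which avoids the open-chain hydroxy aldehyde. The anomeric configuration does not matter because step 3 erases it.

Step 3
Reactants: 4 (4S,5R)-4-(tert-butyldimethylsilyloxy)-5-[(tert-butyldimethylsilyloxy)methyl]oxolan-2-yl acetate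
Product: 5 (2R,3S,5R)-3-(tert-butyldimethylsilyloxy)-2-[(tert-butyldimethylsilyloxy)methyl]-5-methyloxolane
Conditions: AlMe3 (3 equiv), CH2Cl2, −78 → 0 °C
Reagents that add atoms: trimethylaluminium C[Al](C)C
Why: AlMe3 ionises the anomeric acetate and transfers methyl to the five-membered oxocarbenium ion (Lewis acid mediated C-glycosylation). With the C3 silyloxy group pseudoaxial, the nucleophile enters on the inside face of the envelope, cis to the C3 oxygen and trans to the C4 side chain, which sets C5 of the oxolane as R.

Step 4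
Reactants: 5 (2R,3S,5R)-3-(tert-butyldimethylsilyloxy)-2-[(tert-butyldimethylsilyloxy)methyl]-5-methyloxolane
Product: 6 [(2R,3S,5R)-3-(tert-butyldimethylsilyloxy)-5-methyloxolan-2-yl]methanol
Conditions: camphorsulfonic acid (0.1 equiv), MeOH/CH2Cl2 (1:1), 0 °C
Reagents that add atoms: none
Why: Acid-catalysed methanolysis removes the primary silyl ether much faster than the hindered secondary one; stopping at 0 °C should leave the C3 ether in place.

Step 5
Reactants: 6 [(2R,3S,5R)-3-(tert-butyldimethylsilyloxy)-5-methyloxolan-2-yl]methanol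
Product: 7 (2S,3S,5R)-3-(tert-butyldimethylsilyloxy)-5-methyloxolane-2-carbaldehyde
Conditions: TEMPO (10 mol %), PhI(OAc)2, CH2Cl2, 23 °C
Reagents that add atoms: none
Why: Oxoammonium-mediated oxidation of a primary alcohol under neutral, non-epimerising conditions; the α-alkoxy aldehyde is used directly (the descriptor at C2 changes only because of the priority rules).

Step 6
Reactants: 7 (2S,3S,5R)-3-(tert-butyldimethylsilyloxy)-5-methyloxolane-2-carbaldehyde; 8 triethyl 4-phosphonocrotonate [ethyl (2E)-4-(diethoxyphosphoryl)but-2-enoate]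
Product: 9 ethyl (2E,4E)-5-[(2R,3S,5R)-3-(tert-butyldimethylsilyloxy)-5-methyloxolan-2-yl]penta-2,4-dienoate
Conditions: 8, LiN(SiMe3)2, THF, −78 °C; then 7, −78 → 0 °C
Reagents that add atoms: none
Why: Vinylogous Horner–Wadsworth–Emmons olefination; the stabilised γ-anion should give the E alkene while the existing E alkene of 8 is retained. Adding the aldehyde to the preformed anion at −78 °C avoids epimerisation or β-elimination at the α-alkoxy aldehyde.

Step 7
Reactants: 9 ethyl (2E,4E)-5-[(2R,3S,5R)-3-(tert-butyldimethylsilyloxy)-5-methyloxolan-2-yl]penta-2,4-dienoate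
Product: 10 (2E,4E)-5-[(2R,3S,5R)-3-(tert-butyldimethylsilyloxy)-5-methyloxolan-2-yl]penta-2,4-dienoic acid
Conditions: LiOH, THF/MeOH/H2O (3:1:1), 23 °C; then 1 M HCl to pH 4
Reagents that add atoms: lithium hydroxide [Li+].[OH-]
Why: Ester saponification; the secondary silyl ether and the allylic ring ether are stable to aqueous LiOH at room temperature and to brief acidification to pH 4.

Step 8
Reactants: 10 (2E,4E)-5-[(2R,3S,5R)-3-(tert-butyldimethylsilyloxy)-5-methyloxolan-2-yl]penta-2,4-dienoic acid
Product: 12 (3E,5E)-1-[dimethyl(oxo)-λ6-sulfanylidene]-6-[(2R,3S,5R)-3-(tert-butyldimethylsilyloxy)-5-methyloxolan-2-yl]hexa-3,5-dien-2-one, via acid chloride 11 (not isolated)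
Conditions: 1-chloro-N,N,2-trimethylprop-1-en-1-amine, CH2Cl2, 0 °C; then added to Me2S(O)=CH2 (3 equiv, from Me3S(O)I and KOtBu, THF, 65 °C), −10 → 0 °C
Reagents that add atoms: trimethylsulfoxonium iodide C[S+](C)(C)=O.[I-]; 1-chloro-N,N,2-trimethylprop-1-en-1-amine CC(C)=C(Cl)N(C)C (chlorine only in 11)
Why: The α-chloroenamine gives the acid chloride under neutral conditions. C-acylation of the Corey–Chaykovsky methylide at the acyl chloride is far faster than conjugate addition to the diene, and a second equivalent of methylide deprotonates the acylsulfoxonium salt to the stabilised ylide.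

Step 9
Reactants: 13 5-chloro-2,4-dihydroxybenzoic acid
Product: 15 5-chloro-2,4-bis(triisopropylsilyloxy)benzoic acid, via triisopropylsilyl ester 14 (not isolated)
Conditions: TIPSCl (3.5 equiv), imidazole, DMF, 50 °C; then AcOH/THF/H2O (3:1:1), 23 °C
Reagents that add atoms: triisopropylsilyl chloride CC(C)[Si](Cl)(C(C)C)C(C)C
Why: Exhaustive silylation, then selective hydrolysis of the acyloxysilane, which is far more labile to aqueous acid than aryl silyl ethers. The bulky triisopropylsilyl groups are chosen because they resist oxygen-to-oxygen silyl migration and are released by fluoride at the end.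

Step 10
Reactants: 15 5-chloro-2,4-bis(triisopropylsilyloxy)benzoic acid; 12 (3E,5E)-1-[dimethyl(oxo)-λ6-sulfanylidene]-6-[(2R,3S,5R)-3-(tert-butyldimethylsilyloxy)-5-methyloxolan-2-yl]hexa-3,5-dien-2-one
Product: 17 3-[(1E,3E)-4-[(2R,3S,5R)-3-(tert-butyldimethylsilyloxy)-5-methyloxolan-2-yl]buta-1,3-dien-1-yl]-5-chloro-6,8-bis(triisopropylsilyloxy)-1H-isochromen-1-one, via keto acid 16 (not isolated)
Conditions: 15 (1.0 equiv), 12 (1.3 equiv), [Cp*RhCl2]2 (5 mol %), AgSbF6 (20 mol %), NaOAc (30 mol %), 4 Å molecular sieves, ClCH2CH2Cl, 60 °C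
Reagents that add atoms: none
Why: The cationic Cp* complex of trivalent rhodium binds the carboxylate of 15 and cleaves the only ortho C–H (the future C4a–H, acidified by the adjacent chlorine) by acetate-assisted concerted metalation–deprotonation to give a five-membered rhodacycle. Ylide 12 binds through carbon and loses dimethyl sulfoxide to give a rhodium carbene; migratory insertion of the aryl group forms C4a–C4, and protonolysis releases keto acid 16 and returns the catalyst without any external oxidant. Keto acid 16 then closes ring B by 6-exo-trig addition of the carboxyl oxygen to the ketone carbonyl and dehydration to the conjugated enol lactone, forming O2–C3. The closest known reaction type is the C–H/O–H annulation of benzoic acids with α-acyl sulfoxonium ylides to 3-substituted isocoumarins under trivalent rhodium or divalent ruthenium catalysis, here applied to a dienoyl ylide. No stereocentre is formed; the three centres of ring C are remote from the reacting carbon and see no base, and the diene geometry is untouched because the carbene carbon is the former ylide CH. The step needs site selectivity, which the substitution pattern of 15 secures, since C8 bears oxygen and only one ortho C–H exists. It also needs C–H insertion to win over O–H insertion of the acid into the carbene, which the chelation-assisted metalation should secure. The buffered, non-ionising medium and the ketone conjugation protect the allylic C2'–O1' bond until the ring is formed.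

Step 11
Reactants: 17 3-[(1E,3E)-4-[(2R,3S,5R)-3-(tert-butyldimethylsilyloxy)-5-methyloxolan-2-yl]buta-1,3-dien-1-yl]-5-chloro-6,8-bis(triisopropylsilyloxy)-1H-isochromen-1-one
Product: 18 5-chloro-6,8-dihydroxy-3-[(1E,3E)-4-[(2R,3S,5R)-3-hydroxy-5-methyloxolan-2-yl]buta-1,3-dien-1-yl]-1H-isochromen-1-one (CNP0086741.2)
Conditions: Bu4NF/AcOH (1:1, 4 equiv), THF, 0 → 23 °C
Reagents that add atoms: none
Why: Fluoride cleaves the two aryl silyl ethers quickly and the secondary alkyl silyl ether more slowly. The acetic acid buffer keeps the medium near neutral, so neither the enol lactone (base) nor the allylic C2'–O1' bond (acid) is attacked, and no stereocentre is affected.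

## Compound list

1 | 2-deoxy-D-ribono-1,4-lactone [(4S,5R)-4-hydroxy-5-(hydroxymethyl)oxolan-2-one] | O=C1C[C@H](O)[C@@H](CO)O1 | starting material
2 | (4S,5R)-4-(tert-butyldimethylsilyloxy)-5-[(tert-butyldimethylsilyloxy)methyl]oxolan-2-one | O=C1C[C@H](O[Si](C)(C)C(C)(C)C)[C@@H](CO[Si](C)(C)C(C)(C)C)O1 | intermediate
3 | diisobutylaluminium lactolate of 2 (epimeric at the lactol carbon) | CC(C)C[Al](CC(C)C)OC1C[C@H](O[Si](C)(C)C(C)(C)C)[C@@H](CO[Si](C)(C)C(C)(C)C)O1 | intermediate (not isolated)
4 | (4S,5R)-4-(tert-butyldimethylsilyloxy)-5-[(tert-butyldimethylsilyloxy)methyl]oxolan-2-yl acetate (mixture of anomers) | CC(=O)OC1C[C@H](O[Si](C)(C)C(C)(C)C)[C@@H](CO[Si](C)(C)C(C)(C)C)O1 | intermediate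
5 | (2R,3S,5R)-3-(tert-butyldimethylsilyloxy)-2-[(tert-butyldimethylsilyloxy)methyl]-5-methyloxolane | C[C@@H]1C[C@H](O[Si](C)(C)C(C)(C)C)[C@@H](CO[Si](C)(C)C(C)(C)C)O1 | intermediate
6 | [(2R,3S,5R)-3-(tert-butyldimethylsilyloxy)-5-methyloxolan-2-yl]methanol | C[C@@H]1C[C@H](O[Si](C)(C)C(C)(C)C)[C@@H](CO)O1 | intermediate
7 | (2S,3S,5R)-3-(tert-butyldimethylsilyloxy)-5-methyloxolane-2-carbaldehyde | C[C@@H]1C[C@H](O[Si](C)(C)C(C)(C)C)[C@@H](C=O)O1 | intermediate
8 | triethyl 4-phosphonocrotonate [ethyl (2E)-4-(diethoxyphosphoryl)but-2-enoate] | CCOC(=O)/C=C/CP(=O)(OCC)OCC | starting material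
9 | ethyl (2E,4E)-5-[(2R,3S,5R)-3-(tert-butyldimethylsilyloxy)-5-methyloxolan-2-yl]penta-2,4-dienoate | C[C@@H]1C[C@H](O[Si](C)(C)C(C)(C)C)[C@@H](/C=C/C=C/C(=O)OCC)O1 | intermediate
10 | (2E,4E)-5-[(2R,3S,5R)-3-(tert-butyldimethylsilyloxy)-5-methyloxolan-2-yl]penta-2,4-dienoic acid | C[C@@H]1C[C@H](O[Si](C)(C)C(C)(C)C)[C@@H](/C=C/C=C/C(=O)O)O1 | intermediate
11 | (2E,4E)-5-[(2R,3S,5R)-3-(tert-butyldimethylsilyloxy)-5-methyloxolan-2-yl]penta-2,4-dienoyl chloride | C[C@@H]1C[C@H](O[Si](C)(C)C(C)(C)C)[C@@H](/C=C/C=C/C(=O)Cl)O1 | intermediate (not isolated)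
12 | (3E,5E)-1-[dimethyl(oxo)-λ6-sulfanylidene]-6-[(2R,3S,5R)-3-(tert-butyldimethylsilyloxy)-5-methyloxolan-2-yl]hexa-3,5-dien-2-one | C[C@@H]1C[C@H](O[Si](C)(C)C(C)(C)C)[C@@H](/C=C/C=C/C(=O)C=S(C)(C)=O)O1 | intermediate
13 | 5-chloro-2,4-dihydroxybenzoic acid | OC(=O)c1cc(Cl)c(O)cc1O | starting material
14 | triisopropylsilyl 5-chloro-2,4-bis(triisopropylsilyloxy)benzoate | CC(C)[Si](C(C)C)(C(C)C)OC(=O)c1cc(Cl)c(O[Si](C(C)C)(C(C)C)C(C)C)cc1O[Si](C(C)C)(C(C)C)C(C)C | intermediate (not isolated)
15 | 5-chloro-2,4-bis(triisopropylsilyloxy)benzoic acid | OC(=O)c1cc(Cl)c(O[Si](C(C)C)(C(C)C)C(C)C)cc1O[Si](C(C)C)(C(C)C)C(C)C | intermediate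
16 | 3-chloro-2-[(3E,5E)-6-[(2R,3S,5R)-3-(tert-butyldimethylsilyloxy)-5-methyloxolan-2-yl]-2-oxohexa-3,5-dien-1-yl]-4,6-bis(triisopropylsilyloxy)benzoic acid | C[C@@H]1C[C@H](O[Si](C)(C)C(C)(C)C)[C@@H](/C=C/C=C/C(=O)Cc2c(Cl)c(O[Si](C(C)C)(C(C)C)C(C)C)cc(O[Si](C(C)C)(C(C)C)C(C)C)c2C(=O)O)O1 | intermediate (not isolated)
17 | 3-[(1E,3E)-4-[(2R,3S,5R)-3-(tert-butyldimethylsilyloxy)-5-methyloxolan-2-yl]buta-1,3-dien-1-yl]-5-chloro-6,8-bis(triisopropylsilyloxy)-1H-isochromen-1-one | C[C@@H]1C[C@H](O[Si](C)(C)C(C)(C)C)[C@@H](/C=C/C=C/c2cc3c(Cl)c(O[Si](C(C)C)(C(C)C)C(C)C)cc(O[Si](C(C)C)(C(C)C)C(C)C)c3c(=O)o2)O1 | intermediate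
18 | 5-chloro-6,8-dihydroxy-3-[(1E,3E)-4-[(2R,3S,5R)-3-hydroxy-5-methyloxolan-2-yl]buta-1,3-dien-1-yl]-1H-isochromen-1-one (CNP0086741.2) | C[C@@H]1C[C@H](O)[C@@H](/C=C/C=C/c2cc3c(Cl)c(O)cc(O)c3c(=O)o2)O1 | target

## Step count and least certain steps

Total step count: 11. Longest linear sequence: 10 steps (steps 1–8, 10 and 11, from 1 to 18); step 9 is the one-step side branch.

**Step 10 (key step).** The most likely failure is slow metalation of the C–H that is squeezed between the carboxylate and the chlorine. The acid would then be consumed by O–H insertion into the carbene (esterification by the ylide). A second risk is migration or loss of the ortho silyl group on the rhodium carboxylate, which would shut down the directing effect.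

The fallback builds ring B from a benzylic anion instead of a C–H bond. It sets out from 10 and returns at 17.
- Acid 10 is condensed with N,O-dimethylhydroxylamine to give the N-methoxy-N-methyl dienamide F1.
- Commercial methyl 2,4-dihydroxy-6-methylbenzoate F2 is chlorinated with SO2Cl2, which should favour the position next to the methyl group, to give methyl 3-chloro-4,6-dihydroxy-2-methylbenzoate F3.
- F3 is silylated to methyl 3-chloro-2-methyl-4,6-bis(triisopropylsilyloxy)benzoate F4.
- Lateral lithiation of F4 with LiN(i-Pr)2 at −78 °C and acylation with F1 give the keto ester F5.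
- Base-induced enol lactonisation (DBU, toluene) with loss of methanol closes F5 to 17.

**Step 3.** The small, very reactive methyl donor may capture the oxocarbenium ion with poor facial selectivity, or the ring C–O bond may cleave instead of the exocyclic one.

The fallback uses the nucleophile class with the best-documented 1,3-cis preference and then trims it. It sets out from 4 and returns at 5.
- Allyltrimethylsilane and BF3·OEt2 give the C-allyl oxolane F6.
- Ozonolysis with dimethyl sulfide work-up gives the acetaldehyde F7.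
- Tsuji–Wilkinson decarbonylation with RhCl(PPh3)3 turns the CH2CHO group into the methyl group of 5.

**Step 8.** The methylide may add in conjugate fashion to the dienoyl system (cyclopropanation). It may also act as a base on the acid chloride and form a ketene through the allylic C2'–H, which would erode the C2' configuration.

The fallback replaces the ylide by a diazo ketone made without a basic carbon nucleophile at the acyl chloride stage. It sets out from 10 and returns at 17.
- Acid 10 and MeLi (2 equiv) give the dienyl methyl ketone F8.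
- The lithium enolate of F8, from LiN(SiMe3)2, is trifluoroacetylated with 2,2,2-trifluoroethyl trifluoroacetate to give the trifluoroacetyl diketone F9.
- Detrifluoroacetylative diazo transfer with methanesulfonyl azide and triethylamine gives the diazo ketone F10.
- F10 is used with 15 under the conditions of step 10 (same rhodium carbene, loss of dinitrogen) to reach 17.

**Step 11.** The hindered secondary silyl ether may come off too slowly. Prolonged exposure to fluoride could then open the lactone or ionise the allylic C2'–O1' bond before desilylation is complete.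

The fallback changes the order of deprotection so that only aryl silyl ethers are left for the last step. It sets out from 12 and returns at 18.
- Bu4NF in THF removes the alkyl silyl ether of 12 to give the hydroxy ylide F11.
- F11 and 15 under the conditions of step 10 give the hydroxy isocoumarin F12.
- Brief treatment with KF/AcOH at 0 °C cleaves the two aryl silyl ethers within minutes to give 18.

## Further compounds

F1 | step 10 | (2E,4E)-N-methoxy-N-methyl-5-[(2R,3S,5R)-3-(tert-butyldimethylsilyloxy)-5-methyloxolan-2-yl]penta-2,4-dienamide | C[C@@H]1C[C@H](O[Si](C)(C)C(C)(C)C)[C@@H](/C=C/C=C/C(=O)N(C)OC)O1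
F2 | step 10 | methyl 2,4-dihydroxy-6-methylbenzoate | COC(=O)c1c(C)cc(O)cc1O
F3 | step 10 | methyl 3-chloro-4,6-dihydroxy-2-methylbenzoate | COC(=O)c1c(C)c(Cl)c(O)cc1O
F4 | step 10 | methyl 3-chloro-2-methyl-4,6-bis(triisopropylsilyloxy)benzoate | COC(=O)c1c(C)c(Cl)c(O[Si](C(C)C)(C(C)C)C(C)C)cc1O[Si](C(C)C)(C(C)C)C(C)C
F5 | step 10 | methyl 3-chloro-2-[(3E,5E)-6-[(2R,3S,5R)-3-(tert-butyldimethylsilyloxy)-5-methyloxolan-2-yl]-2-oxohexa-3,5-dien-1-yl]-4,6-bis(triisopropylsilyloxy)benzoate | C[C@@H]1C[C@H](O[Si](C)(C)C(C)(C)C)[C@@H](/C=C/C=C/C(=O)Cc2c(Cl)c(O[Si](C(C)C)(C(C)C)C(C)C)cc(O[Si](C(C)C)(C(C)C)C(C)C)c2C(=O)OC)O1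
F6 | step 3 | (2R,3S,5R)-3-(tert-butyldimethylsilyloxy)-2-[(tert-butyldimethylsilyloxy)methyl]-5-(prop-2-en-1-yl)oxolane | C=CC[C@@H]1C[C@H](O[Si](C)(C)C(C)(C)C)[C@@H](CO[Si](C)(C)C(C)(C)C)O1
F7 | step 3 | 2-[(2S,4S,5R)-4-(tert-butyldimethylsilyloxy)-5-[(tert-butyldimethylsilyloxy)methyl]oxolan-2-yl]acetaldehyde | O=CC[C@@H]1C[C@H](O[Si](C)(C)C(C)(C)C)[C@@H](CO[Si](C)(C)C(C)(C)C)O1
F8 | step 8 | (3E,5E)-6-[(2R,3S,5R)-3-(tert-butyldimethylsilyloxy)-5-methyloxolan-2-yl]hexa-3,5-dien-2-one | C[C@@H]1C[C@H](O[Si](C)(C)C(C)(C)C)[C@@H](/C=C/C=C/C(C)=O)O1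
F9 | step 8 | (5E,7E)-8-[(2R,3S,5R)-3-(tert-butyldimethylsilyloxy)-5-methyloxolan-2-yl]-1,1,1-trifluoroocta-5,7-diene-2,4-dione | C[C@@H]1C[C@H](O[Si](C)(C)C(C)(C)C)[C@@H](/C=C/C=C/C(=O)CC(=O)C(F)(F)F)O1
F10 | step 8 | (3E,5E)-1-diazo-6-[(2R,3S,5R)-3-(tert-butyldimethylsilyloxy)-5-methyloxolan-2-yl]hexa-3,5-dien-2-one | C[C@@H]1C[C@H](O[Si](C)(C)C(C)(C)C)[C@@H](/C=C/C=C/C(=O)C=[N+]=[N-])O1
F11 | step 11 | (3E,5E)-1-[dimethyl(oxo)-λ6-sulfanylidene]-6-[(2R,3S,5R)-3-hydroxy-5-methyloxolan-2-yl]hexa-3,5-dien-2-one | C[C@@H]1C[C@H](O)[C@@H](/C=C/C=C/C(=O)C=S(C)(C)=O)O1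
F12 | step 11 | 5-chloro-3-[(1E,3E)-4-[(2R,3S,5R)-3-hydroxy-5-methyloxolan-2-yl]buta-1,3-dien-1-yl]-6,8-bis(triisopropylsilyloxy)-1H-isochromen-1-one | C[C@@H]1C[C@H](O)[C@@H](/C=C/C=C/c2cc3c(Cl)c(O[Si](C(C)C)(C(C)C)C(C)C)cc(O[Si](C(C)C)(C(C)C)C(C)C)c3c(=O)o2)O1
A1 | alternative 1 | 5-chloro-3-[(E)-2-iodoethenyl]-6,8-bis(triisopropylsilyloxy)-1H-isochromen-1-one | I/C=C/c1cc2c(Cl)c(O[Si](C(C)C)(C(C)C)C(C)C)cc(O[Si](C(C)C)(C(C)C)C(C)C)c2c(=O)o1
A2 | alternative 1 | tributyl{(E)-2-[(2R,3S,5R)-3-(tert-butyldimethylsilyloxy)-5-methyloxolan-2-yl]ethenyl}stannane | C[C@@H]1C[C@H](O[Si](C)(C)C(C)(C)C)[C@@H](/C=C/[Sn](CCCC)(CCCC)CCCC)O1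
A3 | alternative 2 | methyl 3-chloro-2-iodo-4,6-bis(triisopropylsilyloxy)benzoate | COC(=O)c1c(I)c(Cl)c(O[Si](C(C)C)(C(C)C)C(C)C)cc1O[Si](C(C)C)(C(C)C)C(C)C
A4 | alternative 2 | (2R,3S,5R)-3-(tert-butyldimethylsilyloxy)-2-[(1E,3E)-hexa-1,3-dien-5-yn-1-yl]-5-methyloxolane | C[C@@H]1C[C@H](O[Si](C)(C)C(C)(C)C)[C@@H](/C=C/C=C/C#C)O1
A5 | alternative 2 | methyl 3-chloro-2-[(3E,5E)-6-[(2R,3S,5R)-3-(tert-butyldimethylsilyloxy)-5-methyloxolan-2-yl]hexa-3,5-dien-1-yn-1-yl]-4,6-bis(triisopropylsilyloxy)benzoate | C[C@@H]1C[C@H](O[Si](C)(C)C(C)(C)C)[C@@H](/C=C/C=C/C#Cc2c(Cl)c(O[Si](C(C)C)(C(C)C)C(C)C)cc(O[Si](C(C)C)(C(C)C)C(C)C)c2C(=O)OC)O1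
A6 | alternative 3 | 5-chloro-3-[(1E,3E)-4-[(2S,3S)-3-[(2R)-2-hydroxypropyl]oxiran-2-yl]buta-1,3-dien-1-yl]-6,8-bis(triisopropylsilyloxy)-1H-isochromen-1-one | C[C@@H](O)C[C@@H]1O[C@H]1/C=C/C=C/c1cc2c(Cl)c(O[Si](C(C)C)(C(C)C)C(C)C)cc(O[Si](C(C)C)(C(C)C)C(C)C)c2c(=O)o1
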